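Readings and results were computed from invented constants; the scatter is artificial.

| setting | noon | dusk | winter | flask |
|---|---|---|---|---|
| electrophile | 0.50 M | 0.50 M | 1 M | 0.50 M |
| free base | 0.40 M | 0.90 M | 0.60 M | 0.600 M |
| protonated nucleophile | 0.90 M | 0.90 M | 0.90 M | 0.900 M |
| remark | run made earlier | run made earlier | run made earlier |  |
| time |  |  |  | 6.0 h |

| run | time / h | electrophile / % | target / % |
|---|---|---|---|
| noon | 0.833 | 61.7 | 35.8 |
| noon | 1.50 | 45.6 | 49.6 |
| noon | 2.50 | 27.6 | 59.0 |
| noon | 3.00 | 22.5 | 65.0 |
| noon | 4.00 | 17.3 | 67.1 |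
| noon | 5.00 | 9.1 | 66.7 |
| noon | 6.00 | 6.3 | 67.8 |
| dusk | 0.333 | 74.4 | 24.3 |
| dusk | 1.00 | 50.2 | 45.2 |
| dusk | 1.50 | 39.9 | 54.7 |
| dusk | 2.50 | 23.5 | 64.0 |
| dusk | 4.00 | 14.8 | 67.9 |
| dusk | 5.00 | 10.3 | 68.4 |
| dusk | 6.00 | 6.1 | 67.6 |
| winter | 0.500 | 75.8 | 24.8 |
| winter | 0.833 | 65.8 | 31.6 |
| winter | 1.50 | 52.8 | 41.8 |
| winter | 3.00 | 36.4 | 53.5 |
| winter | 6.00 | 23.2 | 57.3 |

(scatter of a reading: 1 percentage point)

- the earlier runs do not show how much of nucleophile is bound; that part of a forecast is a guess

- part of the electrophile that has reacted at 6.0 h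
- share of the unused nucleophile that is free and not bound as protonated nucleophile, at 6.0 h

Per hour, I reckoned how far the logarithm of the fraction of electrophile left had fallen by the last reading. This is a mean pseudo-first-order rate. My zero was the case in which free base changes nothing, so noon and dusk should match.

noon: 0.461 /h

dusk: 0.466 /h

Free base rose by a factor of 2.25 from noon to dusk, yet the rates matched. The flask's free base lay between theirs, so I took their mean.

flask rate: 0.463 /h

left at 6.0 h: 6.20%

reacted: 93.8%

The weak link was that neither run had the flask's free base. The winter run had it, but with twice the electrophile. So I multiplied rate by electrophile charge and called the product the drain.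

flask drain: 0.232 M/h

winter drain: 0.244 M/h

The winter drain put the flask at 94.6% reacted, so my figure held.

The forecast gave 94%, within 91.5% to 96%. It gave 20% free, within 8% to 40%, and called that share “largely a guess, because the runs never measured binding”.

The flask reached 92.7% reacted, and 66.9% of its unused nucleophile was free.

    electrophile + nucleophile → acid set free + target (k = 3.35 × 10⁻⁴ /M/s)
    nucleophile + acid set free ⇌ protonated nucleophile, settled at all times (K = 40.6 /M)
    acid set free + free base ⇌ salt of the base, settled at all times (K = 4270 /M)
    crystals ⇌ acid set free, rate k4*(cs4 - [acid set free]) while solid is left; crystals form when [acid set free] > cs4 (solubility = 12.0 mM, k = 0.0299 /s)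
    target ⇌ isomer of the product (K = 0.520, k = 3.70 × 10⁻⁵ /s)

The flask's drain, from 7.27% of electrophile left, was 0.218 M/h. A neighbour flask, charged with 2.0 M of electrophile and otherwise like this one, kept 55.1% of its electrophile at 6.00 h where my drain foretold 49.9%. In the flask, the midpoint of the step to target came at 1.07 h, and that of crystallising a little later, at 1.19 h. At 6.00 h the flask held 0.619 M of crystals against 0.0122 M of acid set free.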